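Readings and results are calculated for substances that don't exist; noise was put on by code.

1. Start from the small charge, the autumn run: at 11 h it has made 0.0194 M of target and still holds 0.141 M of its 0.160 M of reagent.

| flask | starting material | reagent | free catalyst | time |
|---|---|---|---|---|
| dawn | 0.400 M | 0.400 M | 0.0200 M |  |
| autumn | 0.160 M | 0.160 M | 0.0200 M |  |
| dusk | 0.400 M | 0.600 M | 0.0200 M |  |
| summer | 0.400 M | 0.200 M | 0.0400 M | 11 h |

- dawn run (time / h: [target] / M): 0.63: 0.0162; 1.9: 0.0396; 3.6: 0.0594; 5.7: 0.0719; 8.2: 0.0772; 11: 0.0829
- autumn run (time / h: [target] / M): 0.63: 0.0019; 1.9: 0.0099; 3.6: 0.0116; 5.7: 0.0143; 8.2: 0.0172; 11: 0.0194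
- dusk run (time / h: [target] / M): 0.63: 0.0199; 1.9: 0.0536; 3.6: 0.0789; 5.7: 0.0937; 8.2: 0.1018; 11: 0.1049

(scatter of a reading: 0.001 M)

- apparent order in [reagent] of the starting rate, round the charge of the dawn run (the rate where two percent of its starting material have turned into target)
- apparent order in [starting material] of the starting rate, round the charge of the dawn run (the rate where two percent of its starting material have turned into target) (one fixed amount of target, the same in the runs compared)
- target in the summer run at 11 h, as a share of the starting material charged

- Overall: starting material + reagent -> target, with free catalyst as catalyst.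
- Constant volume, constant temperature.
- Readings of a species count what is bound in complexes too.
- "The second partner" is reagent.
- An order is taken over about fifteen percent of the charge, up and down.

2. Compare rates in the dawn run. Between its first two readings target forms at 0.0184 M h⁻¹, between its last two at 0.00204 M h⁻¹, a fall by a factor of 9.02. Its reagent has dropped by a factor of 1.26, so the rate falls faster than the reagent.

3. Treat reagent as pseudo-first-order: it is lost at k'R, where R is its concentration and k' holds starting material and catalyst and may change with time. Then the number of reagent lifetimes spent is L = ln(Rc/(Rc − P)), with Rc the reagent charged and P the target made. The dawn run spends 0.232 by 11 h. Divide by its catalyst charge to get Λ, the lifetimes spent per unit of catalyst charged in that time 11.6 M⁻¹.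

4. Check Λ's weak point on the dusk run, which has the same starting material and catalyst but more reagent. It spends 0.192, fewer lifetimes than the dawn run, so I put the reagent order below one.

5. Reckon the summer run, which has the dawn run's starting material and time. Its reagent charge is smaller than its starting material charge. Taking k' proportional to catalyst, it spends 0.464 lifetimes, so P = Rc(1 − e^(−L)) = 0.0743 M, or 18.6 % of the starting material. The summer run charges less reagent than the dawn run, so by step 4 I expect the flask above this figure.

6. The forecast, on the ground that “The stall tracks time instead”, gives 0.75 in reagent, 1 in starting material and 20.3 % for the summer run.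

7. The flask gives this:

    free catalyst + starting material ⇌ catalyst-substrate complex (21.49 M⁻¹ h⁻¹, 216.0 h⁻¹)
    catalyst-substrate complex + reagent → target + free catalyst (107.6 M⁻¹ h⁻¹)
    starting material → decomposed substrate (0.1868 h⁻¹)
    free catalyst + target → spent catalyst + target (1.426 M⁻¹ h⁻¹)

The summer run reaches 19.7 % at 11 h, above my figure, and the apparent orders round the dawn charge are 0.91 in reagent and 1.0 in starting material. Put back into lifetimes, the summer run spends 0.501, so its Λ is 12.5 M⁻¹ against the dawn run's 11.6 M⁻¹. The dusk run makes target equal to a quarter of its starting material at 7.65 h, which gives a Λ of 9.12 M⁻¹ by that time.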